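## Structural features

The target is a longipinane diester: a bicyclo[3.1.1]hept-3-en-2-one (cyclobutane C1–C2–C8–C7, bridged on one face by C1–C11(=O)–C10=C9(CH3)–C8) whose two one-carbon bridges C2 and C7 are joined on the other face by the chain C3–C4–C5–C6, so that a seven-membered ring (C1 to C7) shares the cyclobutane with the enone ring. This numbering is kept for every intermediate. There are six stereocentres (C1 R, C2 R, C3 R, C5 R, C7 S, C8 R): the four cyclobutane carbons are contiguous and locked by the ring system, C2 is quaternary, and the carbinol carbons C3 (next to C2) and C5 (next to the gem-dimethyl C6) are both neopentyl and stand 1,3-trans across C4. Fragile elements are the strained cyclobutane (α to the C11 carbonyl, and prone to skeletal rearrangement if a cation forms at C9 or C3), the enone, and two different esters on a 1,3-diol (β-elimination, acyl migration, deconjugation of the senecioate). The real difficulty is threefold: a cyclobutane with a quaternary carbon inside a medium ring, two oxygenated centres whose faces differ only through the remote C11/C9 groups, and two different acyl groups on two similar secondary alcohols. The key step exploits the fact that the seven-membered ring is the only uncommon ring and that its C3 carbon is flanked by quaternary C2. Removing C4 leaves a tricyclo[4.4.0.0^{2,7}]decan-3-one that a cis-decalin gives by enolate alkylation, its ketone can enolise only toward C5, and reinsertion of C4 returns a C3 enone whose β-carbon is C5.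

## Logic of the disconnections

33 ⇒ 31 ⇒ 30. The C9=C10 π bond and the free C11 carbonyl are introduced last. This keeps a second enone out of all C3/C5 chemistry and leaves one acid-labile mask to remove. The forward steps must enolise the C11 ketone only toward C10 and leave two esters alone.

30 ⇒ 28 + 29. The O3–acyl bond is cut. The senecioate, the ester most prone to deconjugation, is thus made as late as possible. The forward step must acylate a neopentyl alcohol without moving the double bond.

28 ⇒ 26 + 27. The O5–acyl bond and the C3–H bond are cut together. One redox-neutral step then sets C3 from C5 (1,3-anti), delivers the isovalerate to O5 and leaves O3 free, so the two oxygens never need separate differentiation. It demands intramolecular hydride transfer across a seven-membered ring.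

26 ⇒ 24. The C5–O bond is cut back to the enone. The price is that the facial selectivity at C5 must come from the catalyst, because the substrate is nearly unbiased.

24 ⇒ 21 (key). C3–C4 and C4–C5 are cut and C3–C5 is restored, which removes the seven-membered ring and leaves only common rings. The forward step needs a single enol ether regioisomer and cleavage of the internal cyclopropane bond.

21 ⇒ 19 ⇒ 18. The C2–C8 bond is cut, which opens the cyclobutane to a cis-decalin keto sulfonate. The leaving group on C8 must be trans to the C1–C2 bond, and the more substituted enolate must react.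

18 ⇒ 17 ⇒ 16 ⇒ 15 ⇒ 13. The O–S and C8–O bonds are cut back to a C8=C9 alkene, with O3 carried as a benzyl ether so that only O8 is sulfonylated. Hydroboration must occur on the face of the ring-fusion hydrogens.

13 ⇒ 12 ⇒ 11 ⇒ 10. The ketal C–O bonds are cut and the alkene is returned to C9=C10. One ketalisation both masks C11 and moves the alkene next to C8. The cis ring fusion (C1–H is α to C11) must survive the acid.

10 ⇒ 9 ⇒ 7 ⇒ 6 ⇒ 4. The O3–benzyl, C3–O and C2–CH3 bonds are cut (a 1,2-carbonyl transposition with methylation), leading back to a C2 ketone. C2 must be saturated before C11 becomes a carbonyl, otherwise the ring-A alkene would move into conjugation through C1.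

4 ⇒ 2 + 3, and 2 ⇒ 1. C1–C11 and C7–C8 are cut (Diels–Alder), giving two achiral partners. The cycloaddition must be regio-, endo- and enantioselective on a β-neopentyl enone.

## Other disconnections considered

Alternative 1: The cut removes C1–C7, C6–C7 and C2–C8 at once and unravels the skeleton to the acyclic diphosphate A1.
- **Forward key step:** a longipinene synthase ionises A1 and one cationic cascade closes all three rings and ends by proton loss from C10, giving α-longipinene A2.
- **In its favour:** the complete carbon skeleton, the four ring stereocentres and the C9=C10 alkene with its methyl arise in one operation. On structure and step economy for the skeleton this is clearly better than the chosen plan, which needs 16 steps to reach the same ring system.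
- **Against it here:** A2 carries none of the three oxygens. C11 is allylic and could be oxidised, but C3 and C5 are unactivated methylenes on a ring whose faces are nearly equivalent. Two site- and face-selective C–H hydroxylations and differentiation of the two alcohols would be needed, realistically with engineered oxygenases. The enzyme must also give the drawn enantiomer.
- **Comparison:** enzyme-steered cation chemistry replaces stepwise polar chemistry. The chosen plan is much longer to the skeleton, but its C3 ketone and C4=C5 enone mark C5 and C3 for oxygenation, which the hydrocarbon A2 cannot offer.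

Alternative 2: The cut is C7–C8 (with O–C11 re-formed), leading to the fused δ-lactone A3.
- **Forward key step:** enolisation and O-silylation of A3, then a [3,3] shift through a bridged boat, forms C7–C8, breaks O–C11 and gives the bicyclo[4.1.1]octenone acid A4 with an exocyclic C1=C11 methylene.
- **In its favour:** the rearrangement is stereospecific, with chirality relayed from C2. The seven-membered ring arrives with C3 as a ketone and C5 at the enol ether level, so on placing the ring oxygens it equals or betters the chosen plan.
- **Against it here:** the contraction makes a cyclobutane inside a bicyclo[4.1.1] frame through a forced boat, and the gain from ester to silyl ester must pay for that strain, so the driving force is doubtful. The carboxyl and methylene groups of A4 must then be built over several steps into the C9–C10–C11 enone bridge, C1 must be set, and the C3/C5 reductions remain.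
- **Comparison:** the chosen plan closes the cyclobutane by a strongly exergonic sulfonate displacement and has the six-membered ring from the first C–C bond-forming step. The step count after A4 would probably match or exceed that of the chosen route.

Alternative 3: The cut is C1–C7 and C2–C8 across the cyclobutane, leading to the acyclic trienoyl chloride A5.
- **Forward key step:** triethylamine dehydrochlorinates A5, and the ketene C=C adds across the central trisubstituted alkene to close the cyclobutanone and the six-membered ring together, giving A6.
- **In its favour:** the reaction type is known for bicyclo[3.1.1]heptenones, is suprafacial on the alkene (C1/C2 relative configuration from the E geometry), and gives the C9=C10 alkene and the C3 oxygen directly. For the bicyclic core it is shorter than the chosen plan and at least its equal.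
- **Against it here:** the seven-membered ring must still be closed between C6 (the prenyl terminus, which must become quaternary) and the hindered C7 carbonyl. Cationic or ketyl closure would instead bond the less substituted C5 (six-membered ring). C7 must then be deoxygenated, C5 and C11 oxygenated, and facial control by the C3 stereocentre in the cycloaddition is uncertain.
- **Comparison:** Alternative 3 wins on convergence and on the cyclobutane step. The chosen plan wins on the medium ring (made from a six-membered ring by one-carbon insertion) and on the C5 oxygen.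

Key step: step 16

Remark on numbering: atoms keep the target numbers throughout. In the decalins ring A is C1–C2–C3–C5–C6–C7 and ring B is C1–C11–C10–C9–C8–C7; C4 is absent before step 16.

Remark on C9: C9 is a spectator centre erased in step 21. In 15–32 its methyl is drawn cis to the C2–C8 bond, which is what syn hydroboration (step 10) followed by inversion at C8 (step 14) delivers; a drawing with the methyl toward C7 would not fit this chemistry.

Assumption: the sense of induction of the chiral catalysts in steps 2 and 17 on these substrates is taken to be the one required; the enantiomeric catalyst or ligand would be used otherwise.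

## Route

Step 1
Reactants: 1 3-methylbut-2-enal
Product: 2 (E)-triisopropyl[(3-methylbuta-1,3-dien-1-yl)oxy]silane
Conditions: iPr3SiOTf, Et3N, Et2O, 0 °C to rt
Reagents that add atoms: triisopropylsilyl trifluoromethanesulfonate CC(C)[Si](C(C)C)(C(C)C)OS(=O)(=O)C(F)(F)F
Why: Soft enolisation of the enal at the γ-methyl group and O-silylation give the (E)-1-silyloxydiene (known silyl dienol ether formation); the bulky triisopropylsilyl group resists silyl transfer to the Lewis acid of step 2.

Step 2
Reactants: 2 (E)-triisopropyl[(3-methylbuta-1,3-dien-1-yl)oxy]silane; 3 4,4-dimethylcyclohex-2-en-1-one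
Product: 4 cis-fused Diels–Alder adduct (C2 ketone, C11–OTIPS, C9=C10)
Conditions: (R)-1-(2-methylphenyl)-3,3-diphenyltetrahydro-1H,3H-pyrrolo[1,2-c][1,3,2]oxazaborole·HNTf2 (20 mol%), CH2Cl2, −78 to −20 °C
Reagents that add atoms: none
Why: Catalytic enantioselective Diels–Alder reaction: the C11 silyloxy and C9 methyl groups both make C8 the nucleophilic diene terminus, so C8 bonds to the enone β-carbon C7 and C11 to the α-carbon C1; the endo transition state gives the cis ring fusion with O11 cis to the C1–C2 bond, and the boron Lewis acid bound to the carbonyl screens one enone face and so sets C1 and C7 (C11 is erased in step 8).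

Step 3
Reactants: 4 cis-fused Diels–Alder adduct
Product: 6 C2 enol triflate (C2=C3), via potassium enolate 5 (not isolated)
Conditions: KN(SiMe3)2, THF, −78 °C; PhNTf2, −78 to 0 °C
Reagents that add atoms: N-phenylbis(trifluoromethanesulfonimide) O=S(=O)(N(c1ccccc1)S(=O)(=O)C(F)(F)F)C(F)(F)F
Why: Kinetic deprotonation takes the unhindered C3 methylene rather than the tertiary, flanked C1–H, and O-sulfonylation gives the enol triflate; the low temperature avoids C1 enolisation, which would expel the C11 silyloxy group.

Step 4
Reactants: 6 C2 enol triflate
Product: 7 diene with C2-methyl C2=C3 alkene (C9=C10 and C11–OTIPS unchanged)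
Conditions: MeMgBr, Fe(acac)3 (5 mol%), THF/NMP, −30 to 0 °C
Reagents that add atoms: methylmagnesium bromide C[Mg]Br
Why: Iron-catalysed Kumada-type cross-coupling of an alkenyl triflate with a methyl Grignard reagent installs the C2 methyl group; silyl ethers and isolated alkenes are tolerated.

Step 5
Reactants: 7 diene with C2-methyl C2=C3 alkene
Product: 9 C3 alcohol, via B-alkyl-9-BBN adduct 8 (not isolated)
Conditions: 9-BBN, THF, rt to 50 °C; NaOH, H2O2, 0 °C to rt
Reagents that add atoms: hydrogen peroxide OO
Why: Hydroboration–oxidation puts boron on C3 (next to a CH2), while the ring-B alkene is spared because its boron-accepting carbon C10 is crowded and deactivated by the adjacent TIPS ether. Syn addition is drawn on the face of ring A opposite ring B; the other facial isomer converges, since C3 becomes a ketone and C2 an enolate carbon.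

Step 6
Reactants: 9 C3 alcohol
Product: 10 C3 benzyl ether
Conditions: NaH, BnBr, Bu4NI (cat.), THF/DMF, 0 °C to rt
Reagents that add atoms: benzyl bromide BrCc1ccccc1
Why: Williamson etherification masks O3 so that O8 is the only free hydroxyl when the sulfonate is made; the benzyl ether is orthogonal to the silyl ether, ketal and tosylate.

Step 7
Reactants: 10 C3 benzyl ether
Product: 11 C11 allylic alcohol
Conditions: Bu4NF, THF, rt to 40 °C
Reagents that add atoms: none
Why: Fluoride cleaves the Si–O bond of the secondary allylic silyl ether; the benzyl ether and both alkenes are inert.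

Step 8
Reactants: 11 C11 allylic alcohol
Product: 12 C11 enone (C9=C10)
Conditions: MnO2, CH2Cl2, rt
Reagents that add atoms: none
Why: MnO2 oxidises the allylic alcohol under neutral heterogeneous conditions, so C1–H (now α to a carbonyl) is not epimerised.

Step 9
Reactants: 12 C11 enone
Product: 13 C11 ethylene ketal with C8=C9 alkene
Conditions: HO(CH2)2OH, HC(OEt)3, TsOH·H2O (cat.), CH2Cl2, rt
Reagents that add atoms: ethane-1,2-diol OCCO
Why: Acid-catalysed ketalisation of a conjugated enone with double-bond migration: the dienyl oxocarbenium ion loses the γ-proton at C8 and the dienol ether is reprotonated at C10, giving the dioxolane with the endocyclic trisubstituted C8=C9 alkene (the steroid 4-en-3-one to 5-ene ketal pattern). Orthoformate as water scavenger allows room temperature, which limits enolisation toward C1.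

Step 10
Reactants: 13 C11 ethylene ketal with C8=C9 alkene
Product: 15 C8 alcohol, via C8 alkylborane 14 (not isolated)
Conditions: BH3·THF, THF, 0 °C to rt; NaOH, H2O2, 0 °C to rt
Reagents that add atoms: hydrogen peroxide OO
Why: Hydroboration–oxidation puts boron on the less substituted C8 and H on C9, syn, from the face of ring B that carries the ring-fusion hydrogens, because the other face of C8 is blocked by quaternary C6 on C7. This sets O8 cis to H7 (trans to the C1–C2 bond, as the later backside attack requires) and H9 cis to O8.

Step 11
Reactants: 15 C8 alcohol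
Product: 16 C8 tosylate
Conditions: TsCl, Et3N, Me3N·HCl (cat.), CH2Cl2, 0 °C to rt
Reagents that add atoms: 4-methylbenzenesulfonyl chloride Cc1ccc(cc1)S(=O)(=O)Cl
Why: Sulfonylation with retention at C8; the trimethylamine-catalysed protocol is suited to hindered secondary alcohols.

Step 12
Reactants: 16 C8 tosylate
Product: 17 C3 alcohol C8 tosylate
Conditions: H2 (1 atm), Pd(OH)2/C, EtOAc, rt
Reagents that add atoms: none
Why: Hydrogenolysis of the benzyl ether; the alkyl sulfonate and the dioxolane are inert and no alkene remains.

Step 13
Reactants: 17 C3 alcohol C8 tosylate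
Product: 18 C3 ketone C8 tosylate
Conditions: Dess–Martin periodinane, CH2Cl2, 0 °C to rt
Reagents that add atoms: none
Why: Mild oxidation of the secondary alcohol; any epimerisation at C2 is harmless because C2 becomes an enolate carbon next.

Step 14
Reactants: 18 C3 ketone C8 tosylate
Product: 19 nor-tricyclic ketone (tricyclo[4.4.0.0^{2,7}]decan-3-one skeleton, C11 dioxolane)
Conditions: KOtBu, tBuOH/THF, rt to 50 °C
Reagents that add atoms: none
Why: Intramolecular enolate alkylation (4-exo-tet) under equilibrating conditions: the more substituted C2 enolate, held axial on ring B by the cis fusion, attacks C8 opposite the tosylate with inversion, making C2 quaternary and fixing all four cyclobutane centres. E2 is shut off because H7 and H9 are both cis to the leaving group, and O-alkylation would need a bridgehead enol ether; keto-sulfonate closures to bicyclo[3.1.1]heptanones are the precedent.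

Step 15
Reactants: 19 nor-tricyclic ketone
Product: 21 C3 trimethylsilyl enol ether (C3=C5), via lithium enolate 20 (not isolated)
Conditions: LiN(iPr)2, THF, −78 °C; TMSCl, Et3N, −78 to 0 °C
Reagents that add atoms: chlorotrimethylsilane C[Si](C)(C)Cl
Why: C2 is quaternary and a bridgehead of the new bicycle, so deprotonation is possible only at C5 and O-silylation gives a single enol ether; basic conditions are used because a silyl triflate could open the dioxolane.

Step 16
Reactants: 21 C3 trimethylsilyl enol ether
Product: 24 tricyclic cyclohept-4-en-3-one (C11 dioxolane), via siloxycyclopropane 22 (not isolated), via β-chloro ketone 23 (not isolated)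
Conditions: Et2Zn, CH2I2, CH2Cl2, 0 °C to rt; pyridine quench, solvent exchange; FeCl3, DMF, 0 °C to rt; NaOAc, MeOH, reflux
Reagents that add atoms: diiodomethane ICI
Why: The zinc carbenoid EtZnCH2I transfers CH2 to the electron-rich C3=C5 bond in a concerted syn [2+1] addition (Simmons–Smith), which makes C3–C4 and C4–C5 and gives the 1-siloxybicyclo[4.1.0] unit 22 from either face, both of which converge. Trivalent iron then oxidises the siloxycyclopropane by one electron with loss of the silyl group; the cyclopropyloxy radical cleaves the ring-fusion bond C3–C5, because this gives the C3 carbonyl and a secondary radical inside the enlarged ring (the outer bond would give a primary radical), and a second FeCl3 delivers chlorine to C5 to give 23. Acetate removes HCl across C4–C5 (E1cB) to give the conjugated enone 24. The closest known reaction type is the Saegusa ring expansion of cycloalkanone silyl enol ethers through siloxycyclopropanes to cycloalk-2-enones. The seven-membered ring is therefore not closed end to end: the three-membered ring forms by cheletropic-type addition and the medium ring arises by fragmentation of the shared bond. No stereocentre is created in 24, and C1, C2, C7 and C8 are untouched. The selectivities needed are a single enol ether regioisomer (secured in step 15 by quaternary C2), internal rather than external cyclopropane cleavage (secured by radical stability), and survival of the dioxolane and cyclobutane (DMF-complexed FeCl3 at 0 °C is mild enough). If the enol ether, which lies between two quaternary carbons, reacts sluggishly, the more electrophilic carbenoid CF3CO2ZnCH2I (Et2Zn, CF3CO2H, CH2I2) can be used.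

Step 17
Reactants: 24 tricyclic cyclohept-4-en-3-one
Product: 26 C5 alcohol C3 ketone, via C5 pinacolboronate 25 (not isolated)
Conditions: CuCl (5 mol%), NaOtBu (10 mol%), (R)-1-[(S)-2-(diphenylphosphino)ferrocenyl]ethyldicyclohexylphosphine (6 mol%), B2pin2, MeOH, THF, rt; NaBO3·4H2O, THF/H2O, rt
Reagents that add atoms: sodium perborate [Na+].[Na+].O[B-]1(O)OO[B-](O)(O)OO1
Why: Copper-catalysed conjugate borylation (a monovalent copper boryl adds to the enone β-carbon and methanol protonates the copper enolate), then C–B oxidation with retention. The two faces of C5 differ only through remote groups, so the chiral ligand is relied on to deliver boron to the face turned toward C8/C9; perborate is mild enough to avoid retro-aldol or β-elimination.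

Step 18
Reactants: 26 C5 alcohol C3 ketone; 27 3-methylbutanal
Product: 28 C5 3-methylbutanoate C3 alcohol (1,3-anti)
Conditions: SmI2 (30 mol%), THF, −10 °C
Reagents that add atoms: none
Why: Evans–Tishchenko reduction: the samarium-bound hemiacetal formed from O5 and the aldehyde transfers its hydride intramolecularly to C3 on the face of O5. O3 therefore ends up anti to O5 (toward C1/C11), the isovalerate sits on O5 and O3 is left free, so one step sets C3 and differentiates the two oxygens.

Step 19
Reactants: 28 C5 3-methylbutanoate C3 alcohol; 29 3-methylbut-2-enoyl chloride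
Product: 30 diester with C11 dioxolane
Conditions: DMAP, pyridine, CH2Cl2, 0 to 40 °C
Reagents that add atoms: none
Why: DMAP-catalysed acylation of the hindered alcohol with retention at C3; pyridine rather than a trialkylamine limits vinylketene formation and so keeps the senecioate double bond conjugated.

Step 20
Reactants: 30 diester with C11 dioxolane
Product: 31 diester C11 ketone (C9–H)
Conditions: HCl (2 M aq.), THF, rt
Reagents that add atoms: water O
Why: Acid hydrolysis of the dioxolane; the esters survive dilute acid and C1, a cyclobutane bridgehead, cannot epimerise.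

Step 21
Reactants: 31 diester C11 ketone
Product: 33 target CNP0335239.1, via trimethylsilyl enol ether 32 (not isolated)
Conditions: TMSOTf, Et3N, CH2Cl2, 0 °C; volatiles removed; Pd(OAc)2, MeCN, rt
Reagents that add atoms: none
Why: Saegusa–Ito oxidation: soft enolisation silylates the ketone much faster than the esters and only toward C10 (C1 is a bridgehead); divalent palladium forms the oxa-π-allyl complex and β-hydride elimination of H9 gives the C9=C10 enone and zerovalent palladium, erasing the C9 stereocentre.

## Compound list

1 | 3-methylbut-2-enal | CC(C)=CC=O | starting material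
2 | (E)-triisopropyl[(3-methylbuta-1,3-dien-1-yl)oxy]silane | C=C(C)/C=C/O[Si](C(C)C)(C(C)C)C(C)C | intermediate
3 | 4,4-dimethylcyclohex-2-en-1-one | CC1(C)CCC(=O)C=C1 | starting material
4 | cis-fused 4,4,6-trimethyl-8-(triisopropylsilyloxy)-3,4,4a,5,8,8a-hexahydronaphthalen-1(2H)-one (C2 ketone; O11 cis to the C1–C2 bond; C9=C10; H1 and H7 cis) | O=C1CCC(C)(C)[C@H]2CC(C)=C[C@@H](O[Si](C(C)C)(C(C)C)C(C)C)[C@@H]12 | intermediate
5 | potassium enolate of 4 (C2(OK)=C3) | [K+].[O-]C1=CCC(C)(C)[C@H]2CC(C)=C[C@@H](O[Si](C(C)C)(C(C)C)C(C)C)[C@@H]12 | intermediate
6 | C2 enol triflate (C2=C3) of 4 | FC(F)(F)S(=O)(=O)OC1=CCC(C)(C)[C@H]2CC(C)=C[C@@H](O[Si](C(C)C)(C(C)C)C(C)C)[C@@H]12 | intermediate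
7 | diene: C2-methyl C2=C3 alkene, C9=C10, C11–OTIPS | CC1=CCC(C)(C)[C@H]2CC(C)=C[C@@H](O[Si](C(C)C)(C(C)C)C(C)C)[C@@H]12 | intermediate
8 | C3 B-alkyl-9-borabicyclo[3.3.1]nonane (H2 and B cis, on the face of ring A opposite ring B) | C[C@H]1[C@H](B3C4CCCC3CCC4)CC(C)(C)[C@H]2CC(C)=C[C@@H](O[Si](C(C)C)(C(C)C)C(C)C)[C@@H]12 | intermediate
9 | C3 alcohol (C2–H and C3–OH cis; C2,C3 facial isomer drawn, either converges) | C[C@H]1[C@H](O)CC(C)(C)[C@H]2CC(C)=C[C@@H](O[Si](C(C)C)(C(C)C)C(C)C)[C@@H]12 | intermediate
10 | C3 benzyl ether | C[C@H]1[C@H](OCc3ccccc3)CC(C)(C)[C@H]2CC(C)=C[C@@H](O[Si](C(C)C)(C(C)C)C(C)C)[C@@H]12 | intermediate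
11 | C11 allylic alcohol | C[C@H]1[C@H](OCc3ccccc3)CC(C)(C)[C@H]2CC(C)=C[C@@H](O)[C@@H]12 | intermediate
12 | C11 enone (C9=C10) | C[C@H]1[C@H](OCc3ccccc3)CC(C)(C)[C@H]2CC(C)=CC(=O)[C@@H]12 | intermediate
13 | C11 ethylene ketal with C8=C9 alkene | C[C@H]1[C@H](OCc3ccccc3)CC(C)(C)[C@H]2C=C(C)CC4(OCCO4)[C@@H]12 | intermediate
14 | C8 alkylborane (BH2 on C8, cis to H7 and H9) | C[C@H]1[C@H](OCc3ccccc3)CC(C)(C)[C@H]2[C@H](B)[C@@H](C)CC4(OCCO4)[C@@H]12 | intermediate
15 | C8 alcohol (O8 cis to H7 and H1, trans to the C9 methyl) | C[C@H]1[C@H](OCc3ccccc3)CC(C)(C)[C@H]2[C@H](O)[C@@H](C)CC4(OCCO4)[C@@H]12 | intermediate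
16 | C8 tosylate | C[C@H]1[C@H](OCc3ccccc3)CC(C)(C)[C@H]2[C@H](OS(=O)(=O)c3ccc(C)cc3)[C@@H](C)CC4(OCCO4)[C@@H]12 | intermediate
17 | C3 alcohol C8 tosylate | C[C@H]1[C@H](O)CC(C)(C)[C@H]2[C@H](OS(=O)(=O)c3ccc(C)cc3)[C@@H](C)CC4(OCCO4)[C@@H]12 | intermediate
18 | C3 ketone C8 tosylate | C[C@H]1C(=O)CC(C)(C)[C@H]2[C@H](OS(=O)(=O)c3ccc(C)cc3)[C@@H](C)CC4(OCCO4)[C@@H]12 | intermediate
19 | nor-tricyclic ketone (C3 bonded to C5; C11 dioxolane; C9 methyl cis to the C2–C8 bond) | O=C1CC(C)(C)[C@@H]2[C@H]3C4(OCCO4)C[C@H](C)[C@@H]2[C@]31C | intermediate
20 | lithium enolate of 19 (C3(OLi)=C5) | [Li+].[O-]C1=CC(C)(C)[C@@H]2[C@H]3C4(OCCO4)C[C@H](C)[C@@H]2[C@]31C | intermediate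
21 | nor-tricyclic C3 trimethylsilyl enol ether (key-step precursor) | C[Si](C)(C)OC1=CC(C)(C)[C@@H]2[C@H]3C4(OCCO4)C[C@H](C)[C@@H]2[C@]31C | intermediate
22 | siloxycyclopropane (C3–C4–C5 ring; one facial isomer drawn, either converges) | C[Si](C)(C)O[C@]12C[C@H]1C(C)(C)[C@@H]3[C@H]4C5(OCCO5)C[C@H](C)[C@@H]3[C@]42C | intermediate
23 | β-chloro ketone (C3 ketone, C5–Cl; one C5 epimer drawn, either eliminates) | O=C1C[C@H](Cl)C(C)(C)[C@@H]2[C@H]3C4(OCCO4)C[C@H](C)[C@@H]2[C@]31C | intermediate
24 | tricyclic cyclohept-4-en-3-one, C11 dioxolane (key-step product) | O=C1C=CC(C)(C)[C@@H]2[C@H]3C4(OCCO4)C[C@H](C)[C@@H]2[C@]31C | intermediate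
25 | C5 pinacolboronate C3 ketone (boron on the face toward C8) | O=C1C[C@@H](B5OC(C)(C)C(C)(C)O5)C(C)(C)[C@@H]2[C@H]3C4(OCCO4)C[C@H](C)[C@@H]2[C@]31C | intermediate
26 | C5 alcohol C3 ketone | O=C1C[C@@H](O)C(C)(C)[C@@H]2[C@H]3C4(OCCO4)C[C@H](C)[C@@H]2[C@]31C | intermediate
27 | 3-methylbutanal | CC(C)CC=O | starting material
28 | C5 3-methylbutanoate C3 alcohol (O3 anti to O5) | O[C@@H]1C[C@@H](OC(=O)CC(C)C)C(C)(C)[C@@H]2[C@H]3C4(OCCO4)C[C@H](C)[C@@H]2[C@]31C | intermediate
29 | 3-methylbut-2-enoyl chloride | CC(C)=CC(=O)Cl | starting material
30 | C3 senecioate C5 isovalerate with C11 dioxolane | CC(C)=CC(=O)O[C@@H]1C[C@@H](OC(=O)CC(C)C)C(C)(C)[C@@H]2[C@H]3C4(OCCO4)C[C@H](C)[C@@H]2[C@]31C | intermediate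
31 | diester C11 ketone (C9–H) | CC(C)=CC(=O)O[C@@H]1C[C@@H](OC(=O)CC(C)C)C(C)(C)[C@@H]2[C@H]3C(=O)C[C@H](C)[C@@H]2[C@]31C | intermediate
32 | C11 trimethylsilyl enol ether (C10=C11) of 31 | CC(C)=CC(=O)O[C@@H]1C[C@@H](OC(=O)CC(C)C)C(C)(C)[C@@H]2[C@H]3C(O[Si](C)(C)C)=C[C@H](C)[C@@H]2[C@]31C | intermediate
33 | CNP0335239.1 (C3 senecioate, C5 isovalerate, C9=C10 enone) | CC(C)=CC(=O)O[C@@H]1C[C@@H](OC(=O)CC(C)C)C(C)(C)[C@@H]2[C@H]3C(=O)C=C(C)[C@@H]2[C@]31C | target

## Step count and least certain steps

Total step count: 21. Longest linear sequence: 21 steps (1 to 33); 3, 27 and 29 enter as commercial partners.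

Step 16 (key step). The cyclopropanation may stall because the enol ether lies between two quaternary carbons. The FeCl3 stage may also strip the dioxolane or cleave the outer cyclopropane bond. Fallback: a diazoalkane homologation from ketone 19. TMSCHN2 with BF3·OEt2 (or Sc(OTf)3) at −78 °C should add to the C3 carbonyl, and the less substituted carbon C5 should migrate, giving the C4-silylated cycloheptanone F1. Protodesilylation on work-up (K2CO3, MeOH) would give the saturated cycloheptanone F2. F2 has only one enolisable α-carbon (C4), and dehydrogenation with IBX in DMSO at 70 °C would return the route at 24.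

Step 2. The enone has a neopentyl β-carbon, so conversion may be low. A stepwise or uncatalysed background pathway could erode the enantioselectivity, and silanol may be lost from the β-silyloxy ketone. Fallback: from 2 and 3, a racemic cycloaddition with an achiral Lewis acid (Et2AlCl, toluene, −20 °C) to the racemic adduct F3, then resolution by preparative chromatography on a chiral stationary phase, returning at 4.

Step 9. Acid may enolise the C11 carbonyl toward C1 and epimerise the ring fusion, or the double bond may move to the exocyclic position. Fallback: keep C11 at the alcohol level until C8 is functionalised.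
- From 10, SeO2 (cat.)/tBuOOH allylic oxidation at the ring methylene next to the more substituted alkene carbon should give the C8 allylic alcohol F4, with O8 on the face of the ring-fusion hydrogens.
- Hydroxyl-directed hydrogenation with [Ir(cod)(PCy3)(py)]PF6 should give the saturated C8 alcohol F5, with H9 cis to O8.
- Tosylation gives the C8 tosylate F6, Bu4NF the C11 alcohol F7, and Dess–Martin periodinane the C11 ketone F8.
- Non-equilibrating ketalisation (1,2-bis(trimethylsilyloxy)ethane, TMSOTf cat., −78 °C) returns the route at 16.

Step 14. Alkylation may occur through the less substituted C5 enolate, or the tertiary enolate carbon may fail to reach the hindered secondary sulfonate, so that slow decomposition competes. Fallback: regiospecific, irreversible enolate generation instead of alkoxide equilibration. From 18, thermodynamic silylation (TMSCl, Et3N, DMF, 80 °C) should give the tetrasubstituted C2=C3 trimethylsilyl enol ether F9. Cleavage with MeLi in THF/HMPA releases only the C2 lithium enolate, which should close to 19.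

Step 17. Facial selectivity may be poor, because the catalyst must override a nearly unbiased substrate. The β-hydroxy ketone may also undergo retro-aldol cleavage or β-elimination. Fallback: from 24, catalyst-controlled nucleophilic epoxidation (H2O2, the bis(trifluoroacetate) salt of 9-amino-9-deoxy-epi-quinine, dioxane) to the C4,C5-epoxy ketone F10. Reductive opening at the α-carbon with SmI2 (THF/MeOH, −78 °C) returns the route at 26.

Step 18. Hemiacetal formation and hydride transfer at two neopentyl centres across a seven-membered ring may be slow, and the acyl group may migrate from O5 to O3 on the samarium alkoxide. Fallback: from 26, acylation with 3-methylbutanoyl chloride (pyridine, DMAP, 0 °C) to the C5 isovalerate ketone F11. Reagent-controlled reduction of the C3 ketone (quaternary C2 as the large group) with (S)-2-methyl-CBS-oxazaborolidine and BH3·SMe2 returns the route at 28.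

## Further compounds

F1 | step 16 | C4-trimethylsilyl tricyclic cycloheptan-3-one (one C4 epimer drawn) | O=C1[C@H]([Si](C)(C)C)CC(C)(C)[C@@H]2[C@H]3C4(OCCO4)C[C@H](C)[C@@H]2[C@]31C
F2 | step 16 | tricyclic cycloheptan-3-one with C11 dioxolane | O=C1CCC(C)(C)[C@@H]2[C@H]3C4(OCCO4)C[C@H](C)[C@@H]2[C@]31C
F3 | step 2 | racemic Diels–Alder adduct (racemate of 4, one enantiomer drawn) | O=C1CCC(C)(C)[C@H]2CC(C)=C[C@@H](O[Si](C(C)C)(C(C)C)C(C)C)[C@@H]12
F4 | step 9 | C8 allylic alcohol (C9=C10, C11–OTIPS, C3–OBn) | C[C@H]1[C@H](OCc3ccccc3)CC(C)(C)[C@H]2[C@H](O)C(C)=C[C@@H](O[Si](C(C)C)(C(C)C)C(C)C)[C@@H]12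
F5 | step 9 | saturated C8 alcohol (H9 cis to O8, C11–OTIPS) | C[C@H]1[C@H](OCc3ccccc3)CC(C)(C)[C@H]2[C@H](O)[C@@H](C)C[C@@H](O[Si](C(C)C)(C(C)C)C(C)C)[C@@H]12
F6 | step 9 | C8 tosylate with C11–OTIPS | C[C@H]1[C@H](OCc3ccccc3)CC(C)(C)[C@H]2[C@H](OS(=O)(=O)c3ccc(C)cc3)[C@@H](C)C[C@@H](O[Si](C(C)C)(C(C)C)C(C)C)[C@@H]12
F7 | step 9 | C8 tosylate C11 alcohol | C[C@H]1[C@H](OCc3ccccc3)CC(C)(C)[C@H]2[C@H](OS(=O)(=O)c3ccc(C)cc3)[C@@H](C)C[C@@H](O)[C@@H]12
F8 | step 9 | C8 tosylate C11 ketone | C[C@H]1[C@H](OCc3ccccc3)CC(C)(C)[C@H]2[C@H](OS(=O)(=O)c3ccc(C)cc3)[C@@H](C)CC(=O)[C@@H]12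
F9 | step 14 | C2=C3 trimethylsilyl enol ether of 18 | CC1=C(O[Si](C)(C)C)CC(C)(C)[C@H]2[C@H](OS(=O)(=O)c3ccc(C)cc3)[C@@H](C)CC4(OCCO4)[C@@H]12
F10 | step 17 | C4,C5-epoxy ketone (oxygen on the face toward C8) | O=C1[C@H]2O[C@H]2C(C)(C)[C@@H]3[C@H]4C5(OCCO5)C[C@H](C)[C@@H]3[C@]41C
F11 | step 18 | C5 3-methylbutanoate C3 ketone | O=C1C[C@@H](OC(=O)CC(C)C)C(C)(C)[C@@H]2[C@H]3C4(OCCO4)C[C@H](C)[C@@H]2[C@]31C
A1 | alternative 1 | (2E,6E)-farnesyl diphosphate | CC(C)=CCC/C(C)=C/CC/C(C)=C/COP(=O)(O)OP(=O)(O)O
A2 | alternative 1 | α-longipinene | C1CCC(C)(C)[C@@H]2[C@H]3CC=C(C)[C@@H]2[C@]31C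
A3 | alternative 2 | fused δ-lactone (C9 lactone carbonyl, C8 methylene on C2, O–C11H2 on C1=C7) of the 5-methoxycycloheptadien-3-one | O=C1C[C@@]2(C)C(=O)C=C(OC)C(C)(C)C=C2CO1
A4 | alternative 2 | bicyclo[4.1.1]octenone acid with exocyclic C1=C11 methylene | OC(=O)[C@H]1[C@@H]2C(C)(C)C(OC)=CC(=O)[C@@]1(C)C2=C
A5 | alternative 3 | (2E,6E)-8-(tert-butyldimethylsilyloxy)farnesoyl chloride (C3 R in route numbering) | ClC(=O)/C=C(\C)CC/C=C(\C)[C@H](O[Si](C)(C)C(C)(C)C)CC=C(C)C
A6 | alternative 3 | bicyclo[3.1.1]hept-2-en-6-one with the C3-silyloxy prenyl arm on C2 | CC(C)=CC[C@@H](O[Si](C)(C)C(C)(C)C)[C@@]1(C)[C@@H]2CC=C(C)[C@H]1C2=O
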